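The rate constants were drawn at random within sensible limits; what happens was integrated by code.

    precatalyst → catalyst (k1 = 0.0016 s⁻¹)
    substrate + partner → uncatalysed product (k2 = 0.041 M⁻¹ s⁻¹)
    substrate + partner + catalyst → target + catalyst, rate k3*[substrate]*[partner]*[catalyst]/(1 + ([substrate]/sat3)) (sat3 = 3.6 mM, k3 = 6900 M⁻² s⁻¹)

the same everywhere: partner 0.250 M; precatalyst 1.0 mM; time 6.0 min

| charge | substrate |
|---|---|
| Tuesday's | 0.015 M |
| Wednesday's | 0.050 M |
| Thursday's | 0.15 M |
| Saturday's | 0.50 M |

1. [target] at the end for Tuesday's, Wednesday's, Thursday's, Saturday's, in this order
2. how the row runs (falls, then rises / hardly changes / rises all the way / falls all the way / rises, then falls)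

A charge of 0.250 M of partner and 1.0 mM of precatalyst meets four loadings of substrate, and two colleagues dispute what the loading does to the target.

Ann's view is simple. Substrate is the limiting reagent up to Thursday's, and on Saturday's partner takes that role. If a fixed share of the limiting charge becomes target, the row rises all the way, and Saturday's stands 16.7 times above Tuesday's.

Bea denies that the share is fixed. Both routes take one substrate and one partner and are first order in partner, so partner cancels from ρ, the target made per uncatalysed product at a given moment. This leaves ρ = G·[catalyst]/([substrate] + s), where s is the saturation constant 3.6 mM and G, the rate constant of the catalysed step times s over the rate constant of the uncatalysed step, is 606. In the field's terms, ρ is a selectivity factor that moves during the run.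

Bea reckons Saturday's by going round. Partner is consumed against a mean substrate of 0.375 M, which gives a partner lifetime τ of 65.0 s. This is shorter than the precatalyst's half-life of 7.2 min, so catalyst grows about linearly, as k·[precatalyst]·t with k its rate constant, and at τ the ratio is ρ = 0.167. The catalysed route also eats partner, so τ shrinks by the factor one plus ρ, to 55.8 s, and a second round gives ρ = 0.143. The share ρ over one plus ρ, taken of the partner charge, gives Saturday's target as 0.0312 M.

On Thursday's Bea takes τ as the lifetime of substrate against the partner charge, shrunk by the same factor, with a mean substrate of half the charge, and goes round until ρ stands at 0.705, which gives 0.0620 M of target. That figure stands above Tuesday's whole substrate charge of 0.015 M and above her figure for Saturday's, so her row rises, then falls.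

The forecast sides with Bea, at 0.01 M, 0.029 M, 0.068 M and 0.031 M, rises, then falls, with the fall coming where “the uncatalysed reaction uses up the partner before much catalyst has formed”.

The flask gives 0.0101 M, 0.0280 M, 0.0672 M and 0.0307 M, so the row rises, then falls, and Ann's rise holds below the turn, read at 0.23 M.

Saturday's falls through two effects acting together: without the uncatalysed step its target reaches 0.220 M, and without the crowding by substrate 0.183 M. Its end state of 6.15% target to 43.8% uncatalysed product is a ratio of 0.140. On Tuesday's, reckoned as Thursday's was, going round until ρ stands gives 2.46, hence 0.0107 M of target, and that flask holds 0.0101 M.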